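5 questions stand below: 4 ask how much Z ends in a flask, and the other asks which flask holds most.

| flask | J | G | temperature | remark | time |
|---|---|---|---|---|---|
| gamma | 1.9 M | 0.67 M | −5 °C | run made earlier |  |
| alpha | 1.9 M | 2.7 M | 20 °C | run made earlier |  |
| green | 1.9 M | 1.33 M |  | at 0 °C until 30 min, from then on at 40 °C | 2.5 h |
| red | 1.9 M | 1.33 M | 40 °C |  | 2.5 h |
| violet | 1.9 M | 1.33 M | 0 °C |  | 2.5 h |
| ochre | 1.9 M | 1.33 M | 20 °C |  | 2.5 h |

| run | time / h | Z / % | Q / % | J / % |
|---|---|---|---|---|
| gamma | 3.00 | 25 | 1 | 59 |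
| gamma | 6.00 | 16 | 1 | 52 |
| gamma | 8.00 | 12 | 4 | 46 |
| gamma | 12.0 | 8 | 7 | 41 |
| gamma | 15.0 | 8 | 4 | 42 |
| alpha | 0.333 | 69 | 12 | 0 |
| alpha | 1.00 | 51 | 31 | 0 |
| alpha | 2.00 | 38 | 36 | 0 |
| alpha | 2.50 | 31 | 36 | 0 |
| alpha | 4.00 | 22 | 32 | 2 |

(readings scatter by 2 percentage points)

- percent here means J units held: one D counts as two
- the analysis behind the earlier runs scatters by 2 percentage points, standard deviation
- what may be going on: J + G -> Z + X; Z <-> L; G + Q -> E; J + Z -> D; Z <-> Q

- the best flask by amount of Z, in percent of the J charged; "all alike" if 1.5 percentage points covers them all (green / red / violet / ochre / all alike)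
- amount of Z at the end, in percent of the J charged, green
- amount of Z at the end, in percent of the J charged, red
- amount of Z at the end, in percent of the J charged, violet
- amount of Z at the end, in percent of the J charged, ochre

1. Each Z made costs one J and one G, and each D costs one J and one Z. Once G, the limiting reagent, is spent, J and the pool (Z with its products Q, L and E) fall at the same rate. Their ratio is one, time drops out, and pool minus J stays constant.
2. The pool floor is twice the G charge as a fraction of the J charge, less the whole J charge, here 40.0%. Each E takes a G that makes no Z, so the constant is the floor less twice the E formed, and pool = floor + J left − twice E. I set E aside in my reckoning, as a guess.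
3. I test this on gamma, taking its G as spent. At the last reading the rule gives 12.5%, and Z plus Q read 12.0%.
4. My first figure for violet is the floor itself, but that needs its J gone, and this is the weak link.
5. Gamma's first two readings give J loss per hour per unit of Z as 0.205 h⁻¹. For the warmer violet I guess a factor 1.41.
6. With Z near half the charge, violet's surplus J of 30.0% falls to 20.9%, so its pool is 60.9%.
7. Gamma's Q suggests 0.0354 h⁻¹ from Z, which, scaled by the same factor, leaves violet 53.3% as Z. That is my number.

The forecast differs from my number. It names violet, with green 13%, red 12%, violet 38% and ochre 19%: “At 0 °C, Z → Q is slow, so Z stays near 38%.”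

The simulation names violet, with green 14.6%, red 12.9%, violet 47.0% and ochre 17.5%.

    J + G → Z + X (k = 0.00662 M⁻¹ s⁻¹, Ea = 48.0 kJ mol⁻¹)
    Z ⇌ L (K = 3.10, k = 1.33 × 10⁻⁴ s⁻¹, Ea = 93.0 kJ mol⁻¹, ΔH = −58.0 kJ mol⁻¹)
    G + Q → E (k = 6.90 × 10⁻⁴ M⁻¹ s⁻¹, Ea = 82.0 kJ mol⁻¹)
    J + Z → D (k = 0.00102 M⁻¹ s⁻¹, Ea = 56.0 kJ mol⁻¹)
    Z ⇌ Q (K = 0.401, k = 0.00177 s⁻¹, Ea = 81.0 kJ mol⁻¹, ΔH = −50.0 kJ mol⁻¹)
    (constants at 40 °C)

Violet has not come to rest at 2.5 h: 22% of its J and 5.0% of its own G remain. Floor plus J left, less twice that G on the J scale and twice its E of 0.0300%, gives 54.7%, and Z, Q, L and E hold 54.7%. At 25.0 h, violet's J is 4.19% and its E 0.0805%, so the rule gives 44.0%, and the pool holds 44.0%. Inside it, Z has fallen to 9.15% and Q has risen to 33.3%; the Z-Q relaxation half-life of 9.00 h is long against the time. Ochre then holds 9.89% of Z.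

For the neighbour of violet with 0.80 M of G, the same sum with J left 47%, G left 1.1% and E 0.00590% gives 30.2%. Its computed Z, Q, L and E hold 30.2%, of which Z is 25.6%.

The earlier runs and the new flask were computed for substances that don't exist; the scatter is artificial.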